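Ring C carries OH at C1, the ring B ether oxygen at C2 and the ethylene bridge to ring D at C4; this 1,2,4-pattern equals that of a 2-aryloxy-4-alkylcyclohex-2-enone. The route therefore builds ring C from open-chain carbons: 4-(2,5-dimethoxyphenyl)butanal (15) and the vinyl ketone 10, whose aryloxymethyl group already holds rings A and B, are joined by a Robinson annulation. In one operation the C4–C5 bond (Michael addition) and the C2=C3 bond (aldol condensation) form and the six-membered ring closes to enone 18. The oxygen between rings B and C is installed beforehand by alkylating a phenol. Aerobic dehydrogenation and BBr3 demethylation then give the target.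

Key step: step 8

Remark: the target is achiral; 18 is made and used as a racemate, 16, 17 and 19 as unassigned stereoisomer mixtures, and all of this stereochemistry disappears when ring C becomes aromatic.

Step 1
Reactants: 1 (3-methoxybenzyl)triphenylphosphonium chloride; 2 4-(benzyloxy)benzaldehyde
Product: 4 1-(benzyloxy)-4-[2-(3-methoxyphenyl)ethenyl]benzene (expected as an E/Z mixture), via phosphonium ylide 3 (not isolated)
Conditions: KOtBu, THF, 0 °C to rt
Reagents that add atoms: none
Why: Wittig olefination of an aromatic aldehyde by a semi-stabilised benzylic ylide is dependable, and the alkene geometry is irrelevant because the double bond is saturated in step 2.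

Step 2
Reactants: 4 1-(benzyloxy)-4-[2-(3-methoxyphenyl)ethenyl]benzene
Product: 5 4-[2-(3-methoxyphenyl)ethyl]phenol
Conditions: H2 (1 atm), 10% Pd/C, EtOAc/MeOH, rt
Reagents that add atoms: none
Why: Catalytic hydrogenation over palladium metal should saturate the stilbene and cleave the benzyl ether by hydrogenolysis in the same flask, while the aryl methyl ether is inert.

Step 3
Reactants: 5 4-[2-(3-methoxyphenyl)ethyl]phenol; 6 2-chloro-N-methoxy-N-methylacetamide
Product: 7 N-methoxy-2-{4-[2-(3-methoxyphenyl)ethyl]phenoxy}-N-methylacetamide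
Conditions: K2CO3, KI (cat.), MeCN, 70 °C
Reagents that add atoms: none
Why: Williamson ether synthesis, in which the phenoxide displaces chloride from a carbonyl-activated primary carbon, attaches the future C2–O bond of ring C at an sp3 carbon and delivers the Weinreb amide in one step.

Step 4
Reactants: 7 N-methoxy-2-{4-[2-(3-methoxyphenyl)ethyl]phenoxy}-N-methylacetamide; 8 vinylmagnesium bromide
Product: 10 1-{4-[2-(3-methoxyphenyl)ethyl]phenoxy}but-3-en-2-one, via magnesium chelate 9 (not isolated)
Conditions: CH2=CHMgBr (1.3 equiv), THF, −78 to 0 °C; inverse quench into cold 1 M HCl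
Reagents that add atoms: none
Why: Weinreb ketone synthesis, in which the five-membered magnesium chelate blocks a second addition and the inverse quench into cold acid protonates the released N,O-dimethylhydroxylamine before it can add to the new vinyl ketone.

Step 5
Reactants: 11 2-iodo-1,4-dimethoxybenzene; 12 but-3-yn-1-ol
Product: 13 4-(2,5-dimethoxyphenyl)but-3-yn-1-ol
Conditions: PdCl2(PPh3)2 (2 mol%), CuI (4 mol%), Et3N, THF, 50 °C
Reagents that add atoms: none
Why: Sonogashira coupling of an aryl iodide with a terminal alkyne tolerates the free hydroxyl group and installs the complete four-carbon chain on ring D.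

Step 6
Reactants: 13 4-(2,5-dimethoxyphenyl)but-3-yn-1-ol
Product: 14 4-(2,5-dimethoxyphenyl)butan-1-ol
Conditions: H2 (1 atm), 10% Pd/C, EtOAc, rt
Reagents that add atoms: none
Why: Catalytic hydrogenation reduces the aryl alkyne fully to the alkane, and the homopropargylic alcohol has no benzylic or propargylic C–O bond that could be hydrogenolysed.

Step 7
Reactants: 14 4-(2,5-dimethoxyphenyl)butan-1-ol
Product: 15 4-(2,5-dimethoxyphenyl)butanal
Conditions: Dess–Martin periodinane, CH2Cl2, 0 °C to rt
Reagents that add atoms: none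
Why: Dess–Martin oxidation stops at the aldehyde under nearly neutral conditions, so the electron-rich dimethoxyarene is neither oxidised nor drawn into cyclisation onto the new aldehyde.

Step 8
Reactants: 15 4-(2,5-dimethoxyphenyl)butanal (1.3 equiv); 10 1-{4-[2-(3-methoxyphenyl)ethyl]phenoxy}but-3-en-2-one
Product: 18 racemic 4-[2-(2,5-dimethoxyphenyl)ethyl]-2-{4-[2-(3-methoxyphenyl)ethyl]phenoxy}cyclohex-2-en-1-one, via keto aldehyde 16 (not isolated), via ketol 17 (not isolated)
Conditions: Et2NSiMe3 (20 mol%), MeCN, 0 °C to rt, 10 added slowly; then 0.1 M aq KOH, nBu4NOH (cat.), THF/Et2O, rt to 40 °C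
Reagents that add atoms: none
Why: Diethylamine released from Et2NSiMe3 turns 15 into its enamine, which adds through its β-carbon to the terminal carbon of vinyl ketone 10 (C4–C5 bond) and is hydrolysed to keto aldehyde 16; hydroxide then enolises 16 at the aryloxymethylene carbon, this enolate attacks the aldehyde carbon (C2–C3 bond) to give ketol 17, and E1cB loss of water gives 18. The closest known reaction type is the amine-catalysed Robinson annulation of α-monosubstituted aldehydes with methyl vinyl ketone to 4-substituted cyclohex-2-enones, run here with a vinyl ketone whose enolisable methyl group bears an aryloxy substituent. The single ring is closed in the 6-(enolendo)-exo-trig mode. The stereocentre at C4 arises without control as a racemate, which is acceptable because this carbon becomes sp2 in step 9. The step needs regioselective aldol closure, which is secured because only the aryloxymethylene enolate reaches the aldehyde through a six-membered transition state (the two other enolates could only give cyclobutanols) and because the flanking carbonyl group and ether oxygen make these protons the most acidic ones. Strong acid is avoided in both stages so that the aldehyde cannot cyclise onto the electron-rich ring D.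

Step 9
Reactants: 18 racemic 4-[2-(2,5-dimethoxyphenyl)ethyl]-2-{4-[2-(3-methoxyphenyl)ethyl]phenoxy}cyclohex-2-en-1-one
Product: 20 4-[2-(2,5-dimethoxyphenyl)ethyl]-2-{4-[2-(3-methoxyphenyl)ethyl]phenoxy}phenol, via cross-conjugated dienone 19 (not isolated)
Conditions: Pd(OCOCF3)2 (5 mol%), 2-(dimethylamino)pyridine (10 mol%), TsOH·H2O (20 mol%), O2 (1 atm), DMSO, 80 °C
Reagents that add atoms: none
Why: Aerobic dehydrogenation of a cyclohexenone by divalent palladium, in which the palladium enolate at C6 undergoes β-hydride elimination from C5 to give dienone 19 that tautomerises at once to the phenol while O2 reoxidises the palladium hydride, leaves aryl ethers untouched.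

Step 10
Reactants: 20 4-[2-(2,5-dimethoxyphenyl)ethyl]-2-{4-[2-(3-methoxyphenyl)ethyl]phenoxy}phenol
Product: 21 2-[2-(4-hydroxy-3-{4-[2-(3-hydroxyphenyl)ethyl]phenoxy}phenyl)ethyl]benzene-1,4-diol (target)
Conditions: BBr3 (6 equiv), CH2Cl2, −78 °C to rt; then H2O, work-up under N2
Reagents that add atoms: none
Why: Lewis acid ether cleavage with BBr3 removes the three methyl groups by bromide attack on the boron-activated O–CH3 carbons, whereas the diaryl ether offers no sp3 carbon for such attack and should survive.

Compound list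
1 | (3-methoxybenzyl)triphenylphosphonium chloride | COc1cccc(C[P+](c2ccccc2)(c2ccccc2)c2ccccc2)c1.[Cl-] | starting material
2 | 4-(benzyloxy)benzaldehyde | O=Cc1ccc(OCc2ccccc2)cc1 | starting material
3 | (3-methoxybenzylidene)triphenylphosphorane (not isolated) | COc1cccc(C=P(c2ccccc2)(c2ccccc2)c2ccccc2)c1 | intermediate
4 | 1-(benzyloxy)-4-[2-(3-methoxyphenyl)ethenyl]benzene, E/Z mixture | COc1cccc(C=Cc2ccc(OCc3ccccc3)cc2)c1 | intermediate
5 | 4-[2-(3-methoxyphenyl)ethyl]phenol | COc1cccc(CCc2ccc(O)cc2)c1 | intermediate
6 | 2-chloro-N-methoxy-N-methylacetamide | CON(C)C(=O)CCl | starting material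
7 | N-methoxy-2-{4-[2-(3-methoxyphenyl)ethyl]phenoxy}-N-methylacetamide | COc1cccc(CCc2ccc(OCC(=O)N(C)OC)cc2)c1 | intermediate
8 | vinylmagnesium bromide | C=C[Mg]Br | starting material
9 | bromomagnesium alkoxide of the tetrahedral adduct of 7 and 8 (not isolated) | C=CC(O[Mg]Br)(COc1ccc(CCc2cccc(OC)c2)cc1)N(C)OC | intermediate
10 | 1-{4-[2-(3-methoxyphenyl)ethyl]phenoxy}but-3-en-2-one | C=CC(=O)COc1ccc(CCc2cccc(OC)c2)cc1 | intermediate
11 | 2-iodo-1,4-dimethoxybenzene | COc1ccc(OC)c(I)c1 | starting material
12 | but-3-yn-1-ol | C#CCCO | starting material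
13 | 4-(2,5-dimethoxyphenyl)but-3-yn-1-ol | COc1ccc(OC)c(C#CCCO)c1 | intermediate
14 | 4-(2,5-dimethoxyphenyl)butan-1-ol | COc1ccc(OC)c(CCCCO)c1 | intermediate
15 | 4-(2,5-dimethoxyphenyl)butanal | COc1ccc(OC)c(CCCC=O)c1 | intermediate
16 | racemic 2-[2-(2,5-dimethoxyphenyl)ethyl]-6-{4-[2-(3-methoxyphenyl)ethyl]phenoxy}-5-oxohexanal (not isolated) | O=CC(CCc1cc(OC)ccc1OC)CCC(=O)COc1ccc(CCc2cccc(OC)c2)cc1 | intermediate
17 | 4-[2-(2,5-dimethoxyphenyl)ethyl]-3-hydroxy-2-{4-[2-(3-methoxyphenyl)ethyl]phenoxy}cyclohexan-1-one, diastereomer mixture (not isolated) | O=C1CCC(CCc2cc(OC)ccc2OC)C(O)C1Oc1ccc(CCc2cccc(OC)c2)cc1 | intermediate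
18 | racemic 4-[2-(2,5-dimethoxyphenyl)ethyl]-2-{4-[2-(3-methoxyphenyl)ethyl]phenoxy}cyclohex-2-en-1-one | O=C1CCC(CCc2cc(OC)ccc2OC)C=C1Oc1ccc(CCc2cccc(OC)c2)cc1 | intermediate
19 | racemic 4-[2-(2,5-dimethoxyphenyl)ethyl]-2-{4-[2-(3-methoxyphenyl)ethyl]phenoxy}cyclohexa-2,5-dien-1-one (not isolated) | O=C1C=CC(CCc2cc(OC)ccc2OC)C=C1Oc1ccc(CCc2cccc(OC)c2)cc1 | intermediate
20 | 4-[2-(2,5-dimethoxyphenyl)ethyl]-2-{4-[2-(3-methoxyphenyl)ethyl]phenoxy}phenol | COc1cccc(CCc2ccc(Oc3cc(CCc4cc(OC)ccc4OC)ccc3O)cc2)c1 | intermediate
21 | 2-[2-(4-hydroxy-3-{4-[2-(3-hydroxyphenyl)ethyl]phenoxy}phenyl)ethyl]benzene-1,4-diol | Oc1cccc(CCc2ccc(Oc3cc(CCc4cc(O)ccc4O)ccc3O)cc2)c1 | target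

Total step count: 10.
Longest linear sequence: 7 steps (steps 1, 2, 3, 4, 8, 9 and 10); the aldehyde branch (steps 5 to 7) joins at step 8.

Steps most likely to fail

Step 8. The vinyl ketone may be consumed by oligomerisation through its own acidic aryloxymethylene position or by amine conjugate addition faster than the enamine adds. The aldehyde may also self-condense, and the base stage may stall at the ketol or revert by retro-Michael cleavage. The fallback gives up the ring construction and forms the diaryl ether by copper catalysis; it sets out from phenol 5 and comes back to the route at phenol 20. Ullmann ether coupling of 5 with commercial 4-(benzyloxy)-3-bromobenzaldehyde (CuI, N,N-dimethylglycine hydrochloride, Cs2CO3, dioxane, 90 °C) should give 4-(benzyloxy)-3-{4-[2-(3-methoxyphenyl)ethyl]phenoxy}benzaldehyde F1. (2,5-Dimethoxybenzyl)triphenylphosphonium chloride F2, obtained from commercial 2,5-dimethoxybenzyl chloride and PPh3 in hot toluene, is deprotonated with KOtBu in THF to (2,5-dimethoxybenzylidene)triphenylphosphorane F3. Wittig reaction of F3 with F1 should give 1-(benzyloxy)-4-[2-(2,5-dimethoxyphenyl)ethenyl]-2-{4-[2-(3-methoxyphenyl)ethyl]phenoxy}benzene F4. Hydrogenation of F4 (H2, 10% Pd/C, EtOAc/MeOH) saturates the alkene and removes the benzyl group, giving 20, from which step 10 follows unchanged.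

Step 9. Palladation may be slow at the hindered, oxygen-substituted enone, and acid-promoted hydrolysis of the enol ether by the water that forms could compete with dehydrogenation. The fallback replaces catalytic dehydrogenation by a stepwise α'-selenation and elimination; it sets out from enone 18 and comes back at phenol 20. Kinetic deprotonation of 18 at C6 with LiN(iPr)2 (THF, −78 °C) and trapping with PhSeCl should give 4-[2-(2,5-dimethoxyphenyl)ethyl]-2-{4-[2-(3-methoxyphenyl)ethyl]phenoxy}-6-(phenylselanyl)cyclohex-2-en-1-one F5. Oxidation with H2O2 and pyridine in CH2Cl2 at 0 °C gives the corresponding selenoxide F6, whose syn-elimination delivers dienone 19, and this tautomerises to 20.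

Step 4. Conjugate addition of the liberated N,O-dimethylhydroxylamine during the quench, deprotonation of the acidic aryloxymethylene by the Grignard reagent, or polymerisation of the enone on concentration could erode the vinyl ketone. The fallback avoids the amide and makes the enone by oxidation of a storable allylic alcohol; it sets out from phenol 5 and comes back at vinyl ketone 10. Base-mediated opening of commercial 2-vinyloxirane by the phenoxide of 5 at the unsubstituted oxirane carbon (K2CO3, DMF, 80 °C) should give 1-{4-[2-(3-methoxyphenyl)ethyl]phenoxy}but-3-en-2-ol F7. Dess–Martin oxidation of F7 in CH2Cl2 immediately before step 8 gives 10.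

Further compounds
F1 | step 8 | 4-(benzyloxy)-3-{4-[2-(3-methoxyphenyl)ethyl]phenoxy}benzaldehyde | O=Cc1ccc(OCc2ccccc2)c(Oc2ccc(CCc3cccc(OC)c3)cc2)c1
F2 | step 8 | (2,5-dimethoxybenzyl)triphenylphosphonium chloride | COc1ccc(OC)c(C[P+](c2ccccc2)(c2ccccc2)c2ccccc2)c1.[Cl-]
F3 | step 8 | (2,5-dimethoxybenzylidene)triphenylphosphorane | COc1ccc(OC)c(C=P(c2ccccc2)(c2ccccc2)c2ccccc2)c1
F4 | step 8 | 1-(benzyloxy)-4-[2-(2,5-dimethoxyphenyl)ethenyl]-2-{4-[2-(3-methoxyphenyl)ethyl]phenoxy}benzene, E/Z mixture | COc1cccc(CCc2ccc(Oc3cc(C=Cc4cc(OC)ccc4OC)ccc3OCc3ccccc3)cc2)c1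
F5 | step 9 | 4-[2-(2,5-dimethoxyphenyl)ethyl]-2-{4-[2-(3-methoxyphenyl)ethyl]phenoxy}-6-(phenylselanyl)cyclohex-2-en-1-one, diastereomer mixture | O=C1C([Se]c2ccccc2)CC(CCc2cc(OC)ccc2OC)C=C1Oc1ccc(CCc2cccc(OC)c2)cc1
F6 | step 9 | selenoxide of F5, 6-(benzeneseleninyl) enone, diastereomer mixture | O=C1C([Se](=O)c2ccccc2)CC(CCc2cc(OC)ccc2OC)C=C1Oc1ccc(CCc2cccc(OC)c2)cc1
F7 | step 4 | racemic 1-{4-[2-(3-methoxyphenyl)ethyl]phenoxy}but-3-en-2-ol | C=CC(O)COc1ccc(CCc2cccc(OC)c2)cc1
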